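**Strategy.** Everything rests on the C5–C6 bond of the side chain (numbered from the ylidene carbon), where the CH2CH2CH2 spacer that leaves the C2 stereocentre meets the methyl-bearing sp2 carbon of the 6E alkene. This sp3–sp2 junction is exploited by a one-pot 9-BBN hydroboration and B-alkyl Suzuki–Miyaura coupling: the allyl group of a finished (Z)-ylidene hydroxymethyl butenolide becomes the spacer and is joined, with retention of geometry, to an (E)-alkenyl iodide that already holds the second E alkene and the furan ring. The precursors are therefore an allyl-substituted butenolide (C11) and a furyl dienyl iodide (C14), and the coupling gives the unprotected target directly.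

Key step: step 15

Remark: epoxide 5 and its descendants 7 and 8 are used as racemates, because that stereocentre leaves as acetone in step 4; all other stereochemistry is as drawn.

**Fragment A: furyl dienyl iodide 14**

Step 1
Reactants: 1 furan-3-ylmethanol
Product: 3 3-(chloromethyl)furan, via furan-3-ylmethyl methanesulfonate 2 (not isolated)
Conditions: MsCl, 2,4,6-collidine, LiCl, DMF, 0 °C
Reagents that add atoms: lithium chloride [Li+].[Cl-]
Why: Mesylation of the primary alcohol and in situ SN2 displacement by chloride should give the chloride under non-acidic conditions that spare the furan ring.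

Step 2
Reactants: 4 geranyl chloride
Product: 5 3-[(3E)-5-chloro-3-methylpent-3-en-1-yl]-2,2-dimethyloxirane (racemic)
Conditions: mCPBA, NaHCO3, CH2Cl2, 0 °C
Reagents that add atoms: 3-chloroperoxybenzoic acid OOC(=O)c1cccc(Cl)c1
Why: Prilezhaev epoxidation should take the electron-rich 6,7-alkene because the 2,3-alkene is deactivated by the allylic chloride, and the racemic stereocentre is removed again in step 4.

Step 3
Reactants: 3 3-(chloromethyl)furan; 5 3-[(3E)-5-chloro-3-methylpent-3-en-1-yl]-2,2-dimethyloxirane
Product: 7 3-[(3E)-6-(furan-3-yl)-3-methylhex-3-en-1-yl]-2,2-dimethyloxirane (racemic), via (furan-3-ylmethyl)magnesium chloride 6 (not isolated)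
Conditions: Mg, THF, rt; then 5, Li2CuCl4 (3 mol %), THF, −10 → 0 °C
Reagents that add atoms: none
Why: In this copper-catalysed Grignard cross-coupling the cuprate should steer the ambident furylmethyl nucleophile to react through its CH2 carbon and displace the primary allylic chloride at the α-carbon (SN2) with the E alkene intact, faster than it opens the trisubstituted epoxide.

Step 4
Reactants: 7 3-[(3E)-6-(furan-3-yl)-3-methylhex-3-en-1-yl]-2,2-dimethyloxirane
Product: 9 (4E)-7-(furan-3-yl)-4-methylhept-4-enal, via vicinal diol 8 (not isolated)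
Conditions: H5IO6, THF/H2O, 0 °C
Reagents that add atoms: none
Why: Acid-catalysed opening of the epoxide by water at the tertiary carbon followed by Malaprade glycol cleavage in the same flask should release the aldehyde (its oxygen being the former epoxide oxygen) and acetone, while the furan and the trisubstituted alkene are inert to periodate.

Step 5
Reactants: 9 (4E)-7-(furan-3-yl)-4-methylhept-4-enal
Product: 10 3-[(3E)-8,8-dibromo-4-methylocta-3,7-dien-1-yl]furan
Conditions: CBr4, PPh3, Et3N, CH2Cl2, 0 °C
Reagents that add atoms: carbon tetrabromide BrC(Br)(Br)Br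
Why: The first stage of the Corey–Fuchs sequence, a Wittig-type dibromoolefination with the ylide formed in situ, is reliable for unhindered aldehydes, and Et3N buffers the acid-sensitive furan.

Step 6
Reactants: 10 3-[(3E)-8,8-dibromo-4-methylocta-3,7-dien-1-yl]furan
Product: 12 3-[(3E)-4-methylnon-3-en-7-yn-1-yl]furan, via lithium acetylide 11 (not isolated)
Conditions: n-BuLi (2.05 equiv), THF, −78 °C; MeI, −78 °C → rt
Reagents that add atoms: iodomethane CI
Why: The second Corey–Fuchs stage (bromine–lithium exchange, Fritsch–Buttenberg–Wiechell rearrangement, deprotonation) gives the acetylide, which is C-methylated by SN2, and holding the base to two equivalents at low temperature should avoid lithiation of the furan.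

Step 7
Reactants: 12 3-[(3E)-4-methylnon-3-en-7-yn-1-yl]furan
Product: 14 3-[(3E,7E)-8-iodo-4-methylnona-3,7-dien-1-yl]furan, via alkenylzirconocene chloride 13 (not isolated)
Conditions: Cp2Zr(H)Cl (2.5 equiv), THF, 50 °C; then I2, THF, 0 °C
Reagents that add atoms: iodine II
Why: Syn-hydrozirconation under equilibrating conditions (excess hydride, heat) should place zirconium on the less hindered methyl-bearing carbon, and iodinolysis with retention then fixes the E geometry, which is set by the syn addition.

**Fragment B: allyl-substituted butenolide 25**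

Step 8
Reactants: 15 (4R)-4-benzyl-3-propanoyl-1,3-oxazolidin-2-one
Product: 17 (4R)-4-benzyl-3-[(2S)-2-methylpent-4-enoyl]-1,3-oxazolidin-2-one, via sodium (Z)-enolate 16 (not isolated)
Conditions: NaN(SiMe3)2, THF, −78 °C; allyl iodide, −78 → −45 °C
Reagents that add atoms: allyl iodide C=CCI
Why: In the Evans asymmetric alkylation the chelated Z-enolate is attacked by allyl iodide on the face opposite the benzyl group of the (R)-auxiliary, which sets the (S) stereocentre.

Step 9
Reactants: 17 (4R)-4-benzyl-3-[(2S)-2-methylpent-4-enoyl]-1,3-oxazolidin-2-one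
Product: 18 (2S)-2-methylpent-4-en-1-ol
Conditions: LiBH4, H2O (1 equiv), Et2O, 0 °C
Reagents that add atoms: none
Why: Reductive cleavage of the imide at the exocyclic carbonyl by borohydride should release the primary alcohol without touching the α-stereocentre or the alkene, and the auxiliary is recovered.

Step 10
Reactants: 18 (2S)-2-methylpent-4-en-1-ol
Product: 19 (2S)-2-methylpent-4-enal
Conditions: Dess–Martin periodinane, NaHCO3, CH2Cl2, 0 °C → rt; used as a solution
Reagents that add atoms: none
Why: Buffered Dess–Martin oxidation is non-basic and should give the α-branched aldehyde without epimerisation, and telescoping avoids loss of this volatile compound.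

Step 11
Reactants: 19 (2S)-2-methylpent-4-enal
Product: 20 (3S)-3-methylhex-5-en-1-yne
Conditions: Ohira–Bestmann reagent, K2CO3, MeOH, 0 °C → rt
Reagents that add atoms: dimethyl (1-diazo-2-oxopropyl)phosphonate COP(=O)(OC)C(=[N+]=[N-])C(C)=O
Why: The Seyferth–Gilbert homologation in its Ohira–Bestmann form runs with mild carbonate at low temperature, so the α-stereocentre should survive and becomes a configurationally stable propargylic centre.

Step 12
Reactants: 21 methyl prop-2-ynoate
Product: 22 methyl (2Z)-2-(hydroxymethyl)-3-iodoprop-2-enoate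
Conditions: MgI2, monomeric CH2O (from cracked paraformaldehyde), CH2Cl2, 0 °C
Reagents that add atoms: magnesium iodide [Mg+2].[I-].[I-]; formaldehyde C=O
Why: In this β-iodo Morita–Baylis–Hillman (iodo-aldol) reaction iodide adds to the propiolate, and the magnesium β-iodoallenolate adds to formaldehyde at the α-carbon under kinetic control, which should give the Z isomer with iodine cis to the ester.

Step 13
Reactants: 22 methyl (2Z)-2-(hydroxymethyl)-3-iodoprop-2-enoate
Product: 23 (2Z)-2-(hydroxymethyl)-3-iodoprop-2-enoic acid
Conditions: LiOH, THF/H2O, 0 °C; then 1 M HCl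
Reagents that add atoms: lithium hydroxide [Li+].[OH-]
Why: Saponification at low temperature should cleave the methyl ester faster than hydroxide can add to the β-iodoacrylate, so the Z geometry is kept.

Step 14
Reactants: 20 (3S)-3-methylhex-5-en-1-yne; 23 (2Z)-2-(hydroxymethyl)-3-iodoprop-2-enoic acid
Product: 25 (5Z)-3-(hydroxymethyl)-5-[(2S)-2-methylpent-4-en-1-ylidene]furan-2(5H)-one, via enynoic acid 24 (not isolated)
Conditions: Pd(PPh3)4 (5 mol %), CuI (10 mol %), Et3N, MeCN, rt
Reagents that add atoms: none
Why: Tandem Sonogashira coupling and 5-exo-dig lactonisation of the cis-disposed carboxylate (anti-oxymetalation, then protodemetalation) should give the Z-ylidene butenolide, while the hydroxymethyl group, trans to the alkyne, cannot cyclise and the propargylic stereocentre is not touched.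

**Fragment union**

Step 15
Reactants: 25 (5Z)-3-(hydroxymethyl)-5-[(2S)-2-methylpent-4-en-1-ylidene]furan-2(5H)-one; 14 3-[(3E,7E)-8-iodo-4-methylnona-3,7-dien-1-yl]furan
Product: 27 (5Z)-5-[(2S,6E,10E)-13-(furan-3-yl)-2,6,10-trimethyltrideca-6,10-dien-1-ylidene]-3-(hydroxymethyl)furan-2(5H)-one, via B-alkyl-9-BBN borinate 26 (not isolated)
Conditions: 9-BBN (2.2 equiv), THF, 0 °C → rt; then 14, Pd(dppf)Cl2 (5 mol %), AsPh3 (10 mol %), 3 M aq. K3PO4, DMF, rt
Reagents that add atoms: none
Why: 9-BBN adds anti-Markovnikov to the monosubstituted alkene of 25 (the free hydroxyl is borylated by the second equivalent and released again on aqueous work-up), then zerovalent palladium inserts into the C–I bond of 14 with retention, the phosphate-activated borinate transfers its primary alkyl group, and reductive elimination forms the C(sp3)–C(sp2) bond. This is a B-alkyl Suzuki–Miyaura coupling, the standard union of a hydroborated terminal alkene with an alkenyl iodide. No ring is closed and no stereocentre is created; the E geometry of the new trisubstituted alkene is that of the iodide, carried through stereoretentive oxidative addition and reductive elimination. The step needs chemoselectivity for the terminal alkene over the two conjugated trisubstituted alkenes of the butenolide, which the steric demand of 9-BBN should secure, and it needs the base-sensitive enol lactone and the C2 stereocentre to survive, for which phosphate base at room temperature and the wide-bite-angle dppf ligand (fast reductive elimination, little β-hydride elimination) are chosen.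

**Compound list**

1 | furan-3-ylmethanol | OCc1ccoc1 | starting material
2 | furan-3-ylmethyl methanesulfonate | CS(=O)(=O)OCc1ccoc1 | intermediate
3 | 3-(chloromethyl)furan | ClCc1ccoc1 | intermediate
4 | geranyl chloride, (2E)-1-chloro-3,7-dimethylocta-2,6-diene | CC(C)=CCC/C(C)=C/CCl | starting material
5 | 3-[(3E)-5-chloro-3-methylpent-3-en-1-yl]-2,2-dimethyloxirane (racemic) | CC1(C)OC1CC/C(C)=C/CCl | intermediate
6 | (furan-3-ylmethyl)magnesium chloride | Cl[Mg]Cc1ccoc1 | intermediate
7 | 3-[(3E)-6-(furan-3-yl)-3-methylhex-3-en-1-yl]-2,2-dimethyloxirane (racemic) | CC1(C)OC1CC/C(C)=C/CCc1ccoc1 | intermediate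
8 | (6E)-9-(furan-3-yl)-2,6-dimethylnon-6-ene-2,3-diol (racemic) | CC(C)(O)C(O)CC/C(C)=C/CCc1ccoc1 | intermediate
9 | (4E)-7-(furan-3-yl)-4-methylhept-4-enal | O=CCC/C(C)=C/CCc1ccoc1 | intermediate
10 | 3-[(3E)-8,8-dibromo-4-methylocta-3,7-dien-1-yl]furan | BrC(Br)=CCC/C(C)=C/CCc1ccoc1 | intermediate
11 | [(5E)-8-(furan-3-yl)-5-methyloct-5-en-1-yn-1-yl]lithium | [Li]C#CCC/C(C)=C/CCc1ccoc1 | intermediate
12 | 3-[(3E)-4-methylnon-3-en-7-yn-1-yl]furan | CC#CCC/C(C)=C/CCc1ccoc1 | intermediate
13 | chlorobis(cyclopentadienyl)[(2E,6E)-9-(furan-3-yl)-6-methylnona-2,6-dien-2-yl]zirconium | C/C(=C\CCc1ccoc1)CC/C=C(\C)[Zr](Cl)(C1C=CC=C1)C1C=CC=C1 | intermediate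
14 | 3-[(3E,7E)-8-iodo-4-methylnona-3,7-dien-1-yl]furan | C/C(=C\CCc1ccoc1)CC/C=C(\C)I | intermediate
15 | (4R)-4-benzyl-3-propanoyl-1,3-oxazolidin-2-one | CCC(=O)N1[C@H](Cc2ccccc2)COC1=O | starting material
16 | sodium (Z)-enolate of 15 | C/C=C(\[O-])N1[C@H](Cc2ccccc2)COC1=O.[Na+] | intermediate
17 | (4R)-4-benzyl-3-[(2S)-2-methylpent-4-enoyl]-1,3-oxazolidin-2-one | C=CC[C@H](C)C(=O)N1[C@H](Cc2ccccc2)COC1=O | intermediate
18 | (2S)-2-methylpent-4-en-1-ol | C=CC[C@H](C)CO | intermediate
19 | (2S)-2-methylpent-4-enal | C=CC[C@H](C)C=O | intermediate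
20 | (3S)-3-methylhex-5-en-1-yne | C=CC[C@H](C)C#C | intermediate
21 | methyl prop-2-ynoate | C#CC(=O)OC | starting material
22 | methyl (2Z)-2-(hydroxymethyl)-3-iodoprop-2-enoate | OC/C(=C/I)C(=O)OC | intermediate
23 | (2Z)-2-(hydroxymethyl)-3-iodoprop-2-enoic acid | OC/C(=C/I)C(=O)O | intermediate
24 | (2Z,6S)-2-(hydroxymethyl)-6-methylnona-2,8-dien-4-ynoic acid | C=CC[C@H](C)C#C/C=C(/CO)C(=O)O | intermediate
25 | (5Z)-3-(hydroxymethyl)-5-[(2S)-2-methylpent-4-en-1-ylidene]furan-2(5H)-one | C=CC[C@H](C)/C=C1/C=C(CO)C(=O)O1 | intermediate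
26 | (5Z)-5-[(2S)-5-(9-borabicyclo[3.3.1]nonan-9-yl)-2-methylpentylidene]-3-{[(9-borabicyclo[3.3.1]nonan-9-yl)oxy]methyl}furan-2(5H)-one | C[C@@H](CCCB1C2CCCC1CCC2)/C=C1/C=C(COB2C3CCCC2CCC3)C(=O)O1 | intermediate
27 | (5Z)-5-[(2S,6E,10E)-13-(furan-3-yl)-2,6,10-trimethyltrideca-6,10-dien-1-ylidene]-3-(hydroxymethyl)furan-2(5H)-one | C/C(=C\CCc1ccoc1)CC/C=C(\C)CCC[C@H](C)/C=C1/C=C(CO)C(=O)O1 | target

**Step count and risks**

Total step count: 15. Longest linear sequence: 7 steps (steps 1 or 2, then 3, 4, 5, 6, 7 and 15).

Steps most likely to fail: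

1. Step 15. The aqueous base may open the enol lactone, 9-BBN may attack the conjugated alkenes or the carbonyl, and the borinate may undergo protodeboronation or β-hydride elimination instead of transmetalation. The fallback sets out from alkyne 20 and forms the same bond on a partner without the lactone. C-Silylation (n-BuLi, then TMSCl) would give trimethyl[(3S)-3-methylhex-5-en-1-yn-1-yl]silane F1. Hydroboration of its terminal alkene with 9-BBN and coupling with iodide 14 (Pd(dppf)Cl2, AsPh3, aq. Cs2CO3, DMF) would give [(3S,7E,11E)-14-(furan-3-yl)-3,7,11-trimethyltetradeca-7,11-dien-1-yn-1-yl]trimethylsilane F2. K2CO3 in MeOH would free the alkyne 3-[(3E,7E,12S)-4,8,12-trimethyltetradeca-3,7-dien-13-yn-1-yl]furan F3. The tandem Sonogashira coupling and lactonisation of step 14 with iodo acid 23 would then build the butenolide last, and the fallback comes back to the route at target 27.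

2. Step 12. Formaldehyde may oligomerise, or the iodoallenolate may be protonated before the aldol event, and the Z isomer may drift to E. The fallback sets out from alkyne 20 and bypasses 22 and 23. Anti-addition of Br2 to commercial propiolic acid would give (2E)-2,3-dibromoprop-2-enoic acid F4. Tandem coupling and lactonisation with 20 (Pd(PPh3)4, CuI, Et3N, MeCN), with oxidative addition at the more reactive β C–Br bond, would give (5Z)-3-bromo-5-[(2S)-2-methylpent-4-en-1-ylidene]furan-2(5H)-one F5. Stille hydroxymethylation with (tributylstannyl)methanol and Pd(PPh3)4 in dioxane would then give butenolide 25, where the route is rejoined.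

3. Step 7. Incomplete equilibration may leave part of the zirconium on C7 and give a regioisomeric iodide that is hard to remove, and excess iodine may attack the furan. The fallback sets out from dibromide 10. n-BuLi and then TMSCl would give [(5E)-8-(furan-3-yl)-5-methyloct-5-en-1-yn-1-yl]trimethylsilane F6. i-Bu2AlH in heptane (net trans-hydroalumination with aluminium geminal to silicon), then MeLi and MeI, would give [(2E,6E)-9-(furan-3-yl)-6-methylnona-2,6-dien-2-yl]trimethylsilane F7, in which regiochemistry is fixed by silicon. Iododesilylation with N-iodosuccinimide in MeCN/ClCH2CN at 0 °C, with retention, would return iodide 14.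

**Further compounds**

F1 | step 15 | trimethyl[(3S)-3-methylhex-5-en-1-yn-1-yl]silane | C=CC[C@H](C)C#C[Si](C)(C)C
F2 | step 15 | [(3S,7E,11E)-14-(furan-3-yl)-3,7,11-trimethyltetradeca-7,11-dien-1-yn-1-yl]trimethylsilane | C/C(=C\CCc1ccoc1)CC/C=C(\C)CCC[C@H](C)C#C[Si](C)(C)C
F3 | step 15 | 3-[(3E,7E,12S)-4,8,12-trimethyltetradeca-3,7-dien-13-yn-1-yl]furan | C/C(=C\CCc1ccoc1)CC/C=C(\C)CCC[C@H](C)C#C
F4 | step 12 | (2E)-2,3-dibromoprop-2-enoic acid | Br/C=C(/Br)C(=O)O
F5 | step 12 | (5Z)-3-bromo-5-[(2S)-2-methylpent-4-en-1-ylidene]furan-2(5H)-one | C=CC[C@H](C)/C=C1/C=C(Br)C(=O)O1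
F6 | step 7 | [(5E)-8-(furan-3-yl)-5-methyloct-5-en-1-yn-1-yl]trimethylsilane | C[Si](C)(C)C#CCC/C(C)=C/CCc1ccoc1
F7 | step 7 | [(2E,6E)-9-(furan-3-yl)-6-methylnona-2,6-dien-2-yl]trimethylsilane | C/C(=C\CCc1ccoc1)CC/C=C(\C)[Si](C)(C)C
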